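1. From the earlier elm run, which read substrates and no product, you asked me for a quick number on the new flask, with the hunch that its product keeps its hand.

| flask | left-handed substrate | right-handed substrate | reagent | remark | time |
|---|---|---|---|---|---|
| elm | 0.020 M | 0.020 M | 8 mM (fed, over 10 min) | run made earlier |  |
| flask | 0.010 M | 0.010 M | 8.00 mM (fed, over 10 min) |  | 2.0 h |

elm run (percent of the left-handed substrate and right-handed substrate together charged)

| time / min | left-handed substrate / % | right-handed substrate / % |
|---|---|---|
| 3.00 | 49.7 | 50.2 |
| 6.00 | 48.2 | 49.8 |
| 10.0 | 45.5 | 50.1 |
| 15.0 | 43.2 | 49.4 |
| 20.0 | 40.9 | 50.2 |
| 25.0 | 40.0 | 49.7 |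

(scatter of a reading: 0.3 percentage points)

- reagent is single-handed; left-handed substrate and right-handed substrate are mirror images of each other, charged as a racemate, each of them at the stated concentration
- an excess is the difference of the two amounts in percent of their sum
- an excess is below zero if the other one leads
- the handed part of reagent does not stay in what it makes, so the products of the two hands are mirror images too

1. part of the left-handed substrate and right-handed substrate charged together that has reacted at 2.0 h
2. excess of left-handed product over right-handed product in the product at 2.0 h
3. excess of right-handed substrate over left-handed substrate among what is left of the two at 2.0 h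

2. I followed one reagent molecule to its fork: left-handed or right-handed substrate. At the last elm reading the two stood at 40.0% and 49.7%, from a half each. The ratio of the logarithms of the fractions left gave 37.1 as the selectivity factor, the ratio of the molecule's chances at that fork with equal amounts of both hands. The figure is a rough reading: it rests on a right-handed drop of 0.3 percentage points against a scatter of 0.3 points.

3. So product as first made should carry an excess of 94.8%. The fraction of right-handed substrate left should be the fraction of left-handed left, raised to one over the factor.

4. The forecast gave c 20% (16% to 23%), eP 97% (90% to 100%) and eS 24% (18% to 29%), calling the right-handed substrate “essentially unreactive and selectivity is high”.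

5. The flask gave c 25.2%, eP 6.62% and eS 32.0%. With 51% of its left-handed substrate left, the factor put the right-handed at 98.2%, so eS at 31.6% and product as made at 92.9%.

    reagent + left-handed substrate → left-handed product (k = 3.25 M⁻¹ min⁻¹)
    reagent + right-handed substrate → right-handed product (k = 0.0617 M⁻¹ min⁻¹)
    reagent ⇌ dormant form (K = 1.73, k = 0.0534 min⁻¹)
    reagent → decomposition product (k = 2.26 × 10⁻⁴ min⁻¹)
    left-handed product ⇌ right-handed product (k = 0.0269 min⁻¹)

6. In this flask the path from reagent and left-handed substrate to left-handed product had 48% of its turnover up to 2.0 h behind it at 0.400 h, while reagent fell from 69.1% of its charge at 0.167 h to 16.4% at 1.00 h. Over the same time left-handed product was turning into right-handed product, with a relaxation half-life of 0.215 h by that step alone, short against 2.0 h, and the product excess went from 76.2% at 0.200 h to 18.5% at 1.00 h.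

7. In the neighbour flask, the same but with 0.0020 M of reagent and with 86% of the left-handed substrate left at the end, the factor put the right-handed at 99.6% and eS at 7.33%. The computed neighbour flask gave eS 7.40% and eP 7.10%.

Readings and results stem from a simulated flask with made-up constants.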